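(The numbers in the tables are calculated for an exercise; noise was put on by code.)

Two questions for these flasks: how much starting material gets used up, and what share of it becomes product.

| flask | starting material | partner | protic impurity | remark | time |
|---|---|---|---|---|---|
| summer | 49 mM | 49 mM | 24.5 mM | run made earlier |  |
| Saturday's | 12 mM | 73.5 mM | 80.0 mM |  | 40 h |
| Wednesday's | 49 mM | 73.5 mM | 24.5 mM |  | 40 h |

summer run (percent of the starting material charged)

| time / h | product / % | starting material / % |
|---|---|---|
| 2.00 | 5.3 | 69.7 |
| 4.00 | 12.7 | 53.0 |
| 6.00 | 17.2 | 41.4 |
| 8.00 | 20.1 | 31.8 |

(each reading ± 0.5 percentage points)

- the numbers in the tables scatter by 0.5 percentage points (one standard deviation)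
- no earlier run changes the charge of protic impurity; that part of a forecast is a guess

* the flask that ends with the higher amount of product, in percent of the starting material charged, or "neither" when 2 percentage points or less lies between them (Saturday's / Wednesday's / neither)
* final product, as a percentage of the starting material charged, in Saturday's
* final product, as a percentage of the starting material charged, in Wednesday's

How fast does the starting material go? Take the fraction left. In the summer run it reads 53.0 % at 4.00 h and 31.8 % at 8.00 h, which read as a steady fall is a half-life of 5.43 h. At that pace 40 h leaves 0.605 %, so I count the starting material as used up, and the end product is then the share.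

What share? Over the same interval product gains 7.4 percentage points while starting material loses 21 points, a share, or selectivity, of 0.349.

But the charges differ, so why should that share hold? It shouldn't. I assume that the odds of product against loss follow [partner]/[protic impurity] as charged, though no earlier run tests the impurity. Those odds divided by that ratio I call the pull: 0.268.

What does it give? Saturday's gets 19.8 % and Wednesday's 44.6 %, so by my reckoning Wednesday's ends higher, by 25 points.

The forecast says Wednesday's, with 10 % (3 % to 24 %) for Saturday's and 38 % (30 % to 48 %) for Wednesday's. Both of my figures stand above the forecast's. On Saturday's it says: “This is a guess because impurity dependence is untested.”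

The flasks give Wednesday's, with 30.2 % in Saturday's and 41.9 % in Wednesday's.

    starting material + partner ⇌ intermediate A (K = 4.30 /M, k = 0.0390 /M/min)
    starting material → intermediate B (k = 6.90 × 10⁻⁴ /min)
    intermediate C ⇌ intermediate D (K = 0.900, k = 0.00590 /min)
    intermediate E → decomposed reagent (k = 0.00270 /min)
    partner + intermediate A → intermediate C (k = 0.580 /M/min)
    starting material + protic impurity → quenched substrate (k = 0.0470 /M/min)
    intermediate C ⇌ product (K = 15.0, k = 0.0260 /min)
    intermediate B ⇌ intermediate E (K = 2.60, k = 0.00160 /min)

In Saturday's, the step of starting material with protic impurity and the step of partner with intermediate A each had 95 % of their turnover behind them by 8.00 h. At 20.0 h in Saturday's, starting material stood at 0.0579 %, product at 30.1 % and quenched substrate at 55.4 %. Reckoned back from the end amounts, the pull is 0.240 in Wednesday's and 0.470 in Saturday's, against the 0.268 read from the summer readings.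

Take Saturday's flask with 180 mM of partner. The pull of 0.268 gives 37.6 %, and that flask gives 52.1 %.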